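**Retrosynthetic overview**
- The target is traced back, by C5 O-demethylation, ring B debenzylation and side-chain oxidation, to a 5,7-dimethoxyflavone; ring C is opened at O1–C2 (cyclodehydration) and at C3–C2 (Baker–Venkataraman acyl transfer) to aryl ketone 18 and ring B acid chloride 20.
- Ketone 18 comes from ortho-acylation (C4a–C4) of the mirror-symmetric phenol 14 with a 5-methylhex-4-enoyl unit that already holds the C3 prenyl group; 14 comes from phenol 12 by O-methylation and debenzylation.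
- Phenol 12 is disconnected by a Danheiser benzannulation into 3-(benzyloxy)cyclobutenone 7 and 1-methoxyalkyne 5, which carries the side chain as a silyl-protected carbinol.
- The strategy rests on ring A (C4a, C5, C6, C7, C8, C8a): a 1,3,5-trioxygenated benzene whose C6 chain lies between the C5 and C7 oxygens, the pattern a vinylketene and ynol ether union gives directly.
- Ring order: ring A (step 4), ring B brought in intact (step 10), ring C (step 12).

Key step: step 4

Remark: the silyloxy-bearing carbon of the side chain is carried as a racemate, because it is oxidised to the ketone in step 13 and the target has no stereocentre.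

**Step 1**
Reactants: 1 chloroacetaldehyde dimethyl acetal; 2 2-isopropyloxirane (racemic)
Product: 4 6-methoxy-2-methylhex-5-yn-3-ol (racemic), via sodium methoxyacetylide 3 (not isolated)
Conditions: NaNH2 (3.1 equiv), liq. NH3, −33 °C; then 2, THF/DMSO, −33 °C → rt; solid NH4Cl
Reagents that add atoms: none
Why: Double elimination (HCl, then methanol) and deprotonation of the chloroacetal with NaNH2 is the classical route to a sodium alkoxyacetylide, which should open the monosubstituted epoxide by SN2 attack at its CH2 terminus and so give the racemic secondary carbinol.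

**Step 2**
Reactants: 4 6-methoxy-2-methylhex-5-yn-3-ol
Product: 5 tert-butyl[(6-methoxy-2-methylhex-5-yn-3-yl)oxy]dimethylsilane (racemic)
Conditions: TBSCl (1.5 equiv), imidazole (3 equiv), DMAP (cat.), DMF, rt → 40 °C
Reagents that add atoms: tert-butyldimethylsilyl chloride, CC(C)(C)[Si](C)(C)Cl
Why: Imidazole-promoted silylation of a secondary alcohol runs under non-acidic conditions, which the acid-sensitive ynol ether should tolerate.

**Step 3**
Reactants: 6 3-ethoxycyclobut-2-en-1-one
Product: 7 3-(benzyloxy)cyclobut-2-en-1-one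
Conditions: BnOH (3 equiv), TsOH·H2O (2 mol %), toluene, 40 °C, 80 mbar (EtOH distilled off)
Reagents that add atoms: benzyl alcohol, OCc1ccccc1
Why: Acid-catalysed alkoxy exchange of a vinylogous ester (addition of benzyl alcohol at C3, loss of ethanol) should be driven to the benzyl enol ether by removal of the volatile ethanol.

**Step 4**
Reactants: 7 3-(benzyloxy)cyclobut-2-en-1-one; 5 tert-butyl[(6-methoxy-2-methylhex-5-yn-3-yl)oxy]dimethylsilane
Product: 12 5-(benzyloxy)-3-methoxy-2-[2-(tert-butyldimethylsilyloxy)-3-methylbutyl]phenol (racemic), via vinylketene 8 (not isolated), via vinylcyclobutenone 9 (not isolated), via dienylketene 10 (not isolated), via cyclohexadienone 11 (not isolated)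
Conditions: 7 (1.0 equiv), 5 (1.3 equiv), toluene (0.5 M), 110 °C, sealed tube; then K2CO3, MeOH, rt
Reagents that add atoms: none
Why: Heating should open cyclobutenone 7 by four-electron electrocyclic ring opening to vinylketene 8, whose ketene C=C adds to ynol ether 5 in a [2+2] cycloaddition to give vinylcyclobutenone 9; a second four-electron opening gives dienylketene 10, which closes ring A by thermal six-electron electrocyclisation (C4a–C5), and cyclohexadienone 11 tautomerises to phenol 12. This is the Danheiser benzannulation of a cyclobutenone with an alkoxyalkyne, a net isomerising union known for resorcinol ethers. No stereocentre is formed, and the racemic silyloxy carbon of the chain is a spectator. The step needs regiocontrol in the [2+2] addition, and the polarised ynol ether secures it: its nucleophilic chain-bearing carbon bonds to the ketene carbonyl carbon (C5–C6) and its methoxy-bearing carbon to the ketene α-carbon (C7–C8), so the chain ends up between the new hydroxyl and the methoxyl. The methoxy ynol ether has no β-hydrogen for retro-ene loss of ketene at 110 °C, and the silyl ether and the benzyl enol ether are inert to heat. The closing carbonate methanolysis should return any product phenol that was acylated by excess vinylketene.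

**Step 5**
Reactants: 12 5-(benzyloxy)-3-methoxy-2-[2-(tert-butyldimethylsilyloxy)-3-methylbutyl]phenol
Product: 13 5-(benzyloxy)-1,3-dimethoxy-2-[2-(tert-butyldimethylsilyloxy)-3-methylbutyl]benzene (racemic)
Conditions: MeI (2 equiv), K2CO3 (2 equiv), DMF, rt
Reagents that add atoms: iodomethane, CI
Why: Williamson O-methylation of the phenoxide makes the C5 and C7 oxygens identical, so the ring becomes symmetric once the benzyl group is removed.

**Step 6**
Reactants: 13 5-(benzyloxy)-1,3-dimethoxy-2-[2-(tert-butyldimethylsilyloxy)-3-methylbutyl]benzene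
Product: 14 4-[2-(tert-butyldimethylsilyloxy)-3-methylbutyl]-3,5-dimethoxyphenol (racemic)
Conditions: H2 (1 atm), 10% Pd/C, EtOAc, rt
Reagents that add atoms: none
Why: Catalytic hydrogenolysis of the aryl benzyl ether should free the future O1 phenol while the silyl ether and methyl ethers stay intact, giving a phenol whose two ortho positions are equivalent.

**Step 7**
Reactants: 15 5-methylhex-4-enoic acid
Product: 16 5-methylhex-4-enoyl chloride
Conditions: (COCl)2 (1.2 equiv), DMF (cat.), CH2Cl2, 0 °C → rt; concentrated and used crude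
Reagents that add atoms: oxalyl chloride, O=C(Cl)C(Cl)=O
Why: Acid chloride formation through the Vilsmeier-type chloroiminium catalyst runs cold and lets HCl escape, so the trisubstituted alkene should survive.

**Step 8**
Reactants: 14 4-[2-(tert-butyldimethylsilyloxy)-3-methylbutyl]-3,5-dimethoxyphenol; 16 5-methylhex-4-enoyl chloride
Product: 18 1-{3-[2-(tert-butyldimethylsilyloxy)-3-methylbutyl]-6-hydroxy-2,4-dimethoxyphenyl}-5-methylhex-4-en-1-one (racemic), via bromomagnesium phenolate 17 (not isolated)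
Conditions: EtMgBr (1.0 equiv), Et2O, 0 °C; solvent switched to toluene; 16 (1.0 equiv), 0 °C → rt
Reagents that add atoms: none
Why: Ortho-selective C-acylation of a bromomagnesium phenolate (a magnesium-templated Friedel–Crafts acylation) delivers the acyl group to the ring carbon next to oxygen; the two ortho positions are equivalent, the para position is blocked, and the absence of a strong Lewis acid should spare the silyl ether and the alkene.

**Step 9**
Reactants: 19 2,4-bis(benzyloxy)benzoic acid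
Product: 20 2,4-bis(benzyloxy)benzoyl chloride
Conditions: (COCl)2 (1.2 equiv), DMF (cat.), CH2Cl2, 0 °C → rt; concentrated and used crude
Reagents that add atoms: oxalyl chloride, O=C(Cl)C(Cl)=O
Why: Standard DMF-catalysed conversion of an aryl carboxylic acid to its chloride, to which the benzyl ethers are inert.

**Step 10**
Reactants: 18 1-{3-[2-(tert-butyldimethylsilyloxy)-3-methylbutyl]-6-hydroxy-2,4-dimethoxyphenyl}-5-methylhex-4-en-1-one; 20 2,4-bis(benzyloxy)benzoyl chloride
Product: 21 4-[2-(tert-butyldimethylsilyloxy)-3-methylbutyl]-3,5-dimethoxy-2-(5-methylhex-4-enoyl)phenyl 2,4-bis(benzyloxy)benzoate (racemic)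
Conditions: pyridine (3 equiv), DMAP (0.1 equiv), CH2Cl2, 0 °C → rt
Reagents that add atoms: none
Why: DMAP-catalysed O-aroylation of the chelated phenol is the first stage of a Baker–Venkataraman sequence and brings ring B in at the future O1.

**Step 11**
Reactants: 21 4-[2-(tert-butyldimethylsilyloxy)-3-methylbutyl]-3,5-dimethoxy-2-(5-methylhex-4-enoyl)phenyl 2,4-bis(benzyloxy)benzoate
Product: 22 1-[2,4-bis(benzyloxy)phenyl]-3-{3-[2-(tert-butyldimethylsilyloxy)-3-methylbutyl]-6-hydroxy-2,4-dimethoxyphenyl}-2-(3-methylbut-2-en-1-yl)propane-1,3-dione (mixture of diastereomers and tautomers)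
Conditions: KOt-Bu (2.5 equiv), THF, 0 °C → rt; aq NH4Cl
Reagents that add atoms: none
Why: Baker–Venkataraman rearrangement: the ketone enolate attacks the ortho ester through a six-membered tetrahedral intermediate and forms the C2–C3 bond with the prenyl group already on C3; the new stereocentre is labile and is lost in step 12.

**Step 12**
Reactants: 22 1-[2,4-bis(benzyloxy)phenyl]-3-{3-[2-(tert-butyldimethylsilyloxy)-3-methylbutyl]-6-hydroxy-2,4-dimethoxyphenyl}-2-(3-methylbut-2-en-1-yl)propane-1,3-dione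
Product: 24 2-[2,4-bis(benzyloxy)phenyl]-6-(2-hydroxy-3-methylbutyl)-5,7-dimethoxy-3-(3-methylbut-2-en-1-yl)-4H-chromen-4-one (racemic), via silyl-protected flavone 23 (not isolated)
Conditions: HCl (1.25 M in MeOH), 45 °C
Reagents that add atoms: none
Why: Acid-catalysed cyclodehydration (6-exo-trig addition of the phenol to the ring B ketone, then loss of water) should close ring C, and the same medium methanolyses the secondary silyl ether while benzyl and methyl ethers persist.

**Step 13**
Reactants: 24 2-[2,4-bis(benzyloxy)phenyl]-6-(2-hydroxy-3-methylbutyl)-5,7-dimethoxy-3-(3-methylbut-2-en-1-yl)-4H-chromen-4-one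
Product: 25 2-[2,4-bis(benzyloxy)phenyl]-5,7-dimethoxy-6-(3-methyl-2-oxobutyl)-3-(3-methylbut-2-en-1-yl)-4H-chromen-4-one
Conditions: Dess–Martin periodinane (1.5 equiv), CH2Cl2, 0 °C → rt
Reagents that add atoms: none
Why: Dess–Martin oxidation of the secondary alcohol to the side-chain ketone is done while all phenols are still masked, so neither the electron-rich rings nor the prenyl alkene should be touched.

**Step 14**
Reactants: 25 2-[2,4-bis(benzyloxy)phenyl]-5,7-dimethoxy-6-(3-methyl-2-oxobutyl)-3-(3-methylbut-2-en-1-yl)-4H-chromen-4-one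
Product: 26 2-(2,4-dihydroxyphenyl)-5-hydroxy-7-methoxy-6-(3-methyl-2-oxobutyl)-3-(3-methylbut-2-en-1-yl)-4H-chromen-4-one (target)
Conditions: BCl3 (1 M in CH2Cl2, 6 equiv), pentamethylbenzene (6 equiv), CH2Cl2, −78 → 0 °C; then H2O
Reagents that add atoms: none
Why: BCl3 should cleave the C5 methyl ether through the six-membered chelate with the C4 carbonyl and remove both aryl benzyl ethers with pentamethylbenzene as cation scavenger (Lewis acid ether cleavage), while the non-chelated C7 methyl ether is left at low temperature.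

**Compound list**
1 | chloroacetaldehyde dimethyl acetal | COC(CCl)OC | starting material
2 | 2-isopropyloxirane (racemic) | CC(C)C1CO1 | starting material
3 | sodium methoxyacetylide | COC#C[Na] | intermediate
4 | 6-methoxy-2-methylhex-5-yn-3-ol (racemic) | COC#CCC(O)C(C)C | intermediate
5 | tert-butyl[(6-methoxy-2-methylhex-5-yn-3-yl)oxy]dimethylsilane (racemic) | COC#CCC(O[Si](C)(C)C(C)(C)C)C(C)C | intermediate
6 | 3-ethoxycyclobut-2-en-1-one | CCOC1=CC(=O)C1 | starting material
7 | 3-(benzyloxy)cyclobut-2-en-1-one | O=C1CC(OCc2ccccc2)=C1 | intermediate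
8 | 3-(benzyloxy)buta-1,3-dien-1-one (vinylketene) | O=C=CC(=C)OCc1ccccc1 | intermediate
9 | 4-[1-(benzyloxy)ethenyl]-3-methoxy-2-[2-(tert-butyldimethylsilyloxy)-3-methylbutyl]cyclobut-2-en-1-one (mixture of diastereomers) | O=C1C(CC(O[Si](C)(C)C(C)(C)C)C(C)C)=C(OC)C1C(=C)OCc1ccccc1 | intermediate
10 | (3E)-5-(benzyloxy)-3-methoxy-2-[2-(tert-butyldimethylsilyloxy)-3-methylbutyl]hexa-1,3,5-trien-1-one (dienylketene, ketene and benzyloxyvinyl groups cis) | O=C=C(CC(O[Si](C)(C)C(C)(C)C)C(C)C)/C(OC)=C\C(=C)OCc1ccccc1 | intermediate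
11 | 5-(benzyloxy)-3-methoxy-2-[2-(tert-butyldimethylsilyloxy)-3-methylbutyl]cyclohexa-2,4-dien-1-one | O=C1CC(OCc2ccccc2)=CC(OC)=C1CC(O[Si](C)(C)C(C)(C)C)C(C)C | intermediate
12 | 5-(benzyloxy)-3-methoxy-2-[2-(tert-butyldimethylsilyloxy)-3-methylbutyl]phenol (racemic) | COc1cc(OCc2ccccc2)cc(O)c1CC(O[Si](C)(C)C(C)(C)C)C(C)C | intermediate
13 | 5-(benzyloxy)-1,3-dimethoxy-2-[2-(tert-butyldimethylsilyloxy)-3-methylbutyl]benzene (racemic) | COc1cc(OCc2ccccc2)cc(OC)c1CC(O[Si](C)(C)C(C)(C)C)C(C)C | intermediate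
14 | 4-[2-(tert-butyldimethylsilyloxy)-3-methylbutyl]-3,5-dimethoxyphenol (racemic) | COc1cc(O)cc(OC)c1CC(O[Si](C)(C)C(C)(C)C)C(C)C | intermediate
15 | 5-methylhex-4-enoic acid | CC(C)=CCCC(=O)O | starting material
16 | 5-methylhex-4-enoyl chloride | CC(C)=CCCC(=O)Cl | intermediate
17 | bromomagnesium 4-[2-(tert-butyldimethylsilyloxy)-3-methylbutyl]-3,5-dimethoxyphenolate | COc1cc(O[Mg]Br)cc(OC)c1CC(O[Si](C)(C)C(C)(C)C)C(C)C | intermediate
18 | 1-{3-[2-(tert-butyldimethylsilyloxy)-3-methylbutyl]-6-hydroxy-2,4-dimethoxyphenyl}-5-methylhex-4-en-1-one (racemic) | COc1cc(O)c(C(=O)CCC=C(C)C)c(OC)c1CC(O[Si](C)(C)C(C)(C)C)C(C)C | intermediate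
19 | 2,4-bis(benzyloxy)benzoic acid | OC(=O)c1ccc(OCc2ccccc2)cc1OCc1ccccc1 | starting material
20 | 2,4-bis(benzyloxy)benzoyl chloride | ClC(=O)c1ccc(OCc2ccccc2)cc1OCc1ccccc1 | intermediate
21 | 4-[2-(tert-butyldimethylsilyloxy)-3-methylbutyl]-3,5-dimethoxy-2-(5-methylhex-4-enoyl)phenyl 2,4-bis(benzyloxy)benzoate (racemic) | COc1cc(OC(=O)c2ccc(OCc3ccccc3)cc2OCc2ccccc2)c(C(=O)CCC=C(C)C)c(OC)c1CC(O[Si](C)(C)C(C)(C)C)C(C)C | intermediate
22 | 1-[2,4-bis(benzyloxy)phenyl]-3-{3-[2-(tert-butyldimethylsilyloxy)-3-methylbutyl]-6-hydroxy-2,4-dimethoxyphenyl}-2-(3-methylbut-2-en-1-yl)propane-1,3-dione (mixture of diastereomers) | COc1cc(O)c(C(=O)C(CC=C(C)C)C(=O)c2ccc(OCc3ccccc3)cc2OCc2ccccc2)c(OC)c1CC(O[Si](C)(C)C(C)(C)C)C(C)C | intermediate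
23 | 2-[2,4-bis(benzyloxy)phenyl]-6-[2-(tert-butyldimethylsilyloxy)-3-methylbutyl]-5,7-dimethoxy-3-(3-methylbut-2-en-1-yl)-4H-chromen-4-one (racemic) | COc1cc2oc(-c3ccc(OCc4ccccc4)cc3OCc3ccccc3)c(CC=C(C)C)c(=O)c2c(OC)c1CC(O[Si](C)(C)C(C)(C)C)C(C)C | intermediate
24 | 2-[2,4-bis(benzyloxy)phenyl]-6-(2-hydroxy-3-methylbutyl)-5,7-dimethoxy-3-(3-methylbut-2-en-1-yl)-4H-chromen-4-one (racemic) | COc1cc2oc(-c3ccc(OCc4ccccc4)cc3OCc3ccccc3)c(CC=C(C)C)c(=O)c2c(OC)c1CC(O)C(C)C | intermediate
25 | 2-[2,4-bis(benzyloxy)phenyl]-5,7-dimethoxy-6-(3-methyl-2-oxobutyl)-3-(3-methylbut-2-en-1-yl)-4H-chromen-4-one | COc1cc2oc(-c3ccc(OCc4ccccc4)cc3OCc3ccccc3)c(CC=C(C)C)c(=O)c2c(OC)c1CC(=O)C(C)C | intermediate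
26 | 2-(2,4-dihydroxyphenyl)-5-hydroxy-7-methoxy-6-(3-methyl-2-oxobutyl)-3-(3-methylbut-2-en-1-yl)-4H-chromen-4-one | COc1cc2oc(-c3ccc(O)cc3O)c(CC=C(C)C)c(=O)c2c(O)c1CC(=O)C(C)C | target

**Step count**
Total: 14 steps. Longest linear sequence: 11 steps (1, 2, 4, 5, 6, 8, 10, 11, 12, 13, 14).

**Steps most likely to fail**

1. Step 4 (benzannulation). The 3-alkoxy group stabilises the cyclobutenone, so its ring opening may be slow. Oligomerisation of the vinylketene, acylation of the product phenol by the ketene, or thermal decay of the ynol ether could then outrun the [2+2] addition. The fallback sets out from epoxide 2 and returns at phenol 14. 3,5-Dimethoxyphenol is silylated (TIPSCl, imidazole, DMF) to (3,5-dimethoxyphenoxy)triisopropylsilane F1. Directed lithiation between the two methoxy groups (n-BuLi, THF, 0 °C) gives 2,6-dimethoxy-4-(triisopropylsilyloxy)phenyllithium F2, which opens 2 at its CH2 terminus (CuI cat., THF, −30 °C) to 1-[2,6-dimethoxy-4-(triisopropylsilyloxy)phenyl]-3-methylbutan-2-ol F3. Silylation (TBSOTf, 2,6-lutidine, CH2Cl2) gives the bis-silyl ether tert-butyl({1-[2,6-dimethoxy-4-(triisopropylsilyloxy)phenyl]-3-methylbutan-2-yl}oxy)dimethylsilane F4. Selective cleavage of the aryl silyl ether (Bu4NF, 1 equiv, THF, 0 °C) gives 14.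

2. Step 8 (ortho-acylation). The phenolate may be acylated at oxygen instead of carbon, or a second acyl group may enter the other ortho position. The fallback sets out from phenol 14 and returns at ketone 18. Phenol 14 is protected (MOMCl, i-Pr2NEt, CH2Cl2) as tert-butyl({1-[2,6-dimethoxy-4-(methoxymethoxy)phenyl]-3-methylbutan-2-yl}oxy)dimethylsilane F5. Directed ortho-metalation between the methoxymethoxy and methoxy groups (n-BuLi, THF, 0 °C) gives aryllithium F6. This is acylated at −78 °C with N-methoxy-N,5-dimethylhex-4-enamide F7 (from acid 15, carbonyldiimidazole, MeNHOMe·HCl) to give 1-{3-[2-(tert-butyldimethylsilyloxy)-3-methylbutyl]-2,4-dimethoxy-6-(methoxymethoxy)phenyl}-5-methylhex-4-en-1-one F8. The acetal ortho to the carbonyl is then cleaved selectively (ZnBr2, n-PrSH, CH2Cl2, 0 °C) to give 18.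

3. Step 14 (one-pot Lewis acid deprotection). The prenyl group may be hydrochlorinated or cyclised, benzyl cations may be captured by the electron-rich rings, the freed C5 hydroxyl may cyclise onto the side-chain ketone, or the C7 methyl ether may also be cleaved. The fallback sets out from ketone 18 and returns at target 26; it protects ring B as allyl ethers so that no cation-forming debenzylation is needed.
   - 2,4-Dihydroxybenzoic acid is perallylated (allyl bromide, K2CO3, DMF) to allyl 2,4-bis(allyloxy)benzoate F9 and saponified (LiOH, THF/H2O) to 2,4-bis(allyloxy)benzoic acid F10.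
   - Coupling with 18 (EDC·HCl, DMAP, CH2Cl2) gives 4-[2-(tert-butyldimethylsilyloxy)-3-methylbutyl]-3,5-dimethoxy-2-(5-methylhex-4-enoyl)phenyl 2,4-bis(allyloxy)benzoate F11.
   - Baker–Venkataraman rearrangement (KOt-Bu, THF) gives 1-[2,4-bis(allyloxy)phenyl]-3-{3-[2-(tert-butyldimethylsilyloxy)-3-methylbutyl]-6-hydroxy-2,4-dimethoxyphenyl}-2-(3-methylbut-2-en-1-yl)propane-1,3-dione F12.
   - Cyclodehydration with desilylation (HCl/MeOH, 45 °C) gives 2-[2,4-bis(allyloxy)phenyl]-6-(2-hydroxy-3-methylbutyl)-5,7-dimethoxy-3-(3-methylbut-2-en-1-yl)-4H-chromen-4-one F13.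
   - Dess–Martin oxidation gives 2-[2,4-bis(allyloxy)phenyl]-5,7-dimethoxy-6-(3-methyl-2-oxobutyl)-3-(3-methylbut-2-en-1-yl)-4H-chromen-4-one F14.
   - Chelation-controlled cleavage of the C5 methyl ether (MgI2·OEt2, THF/toluene, 60 °C) gives 2-[2,4-bis(allyloxy)phenyl]-5-hydroxy-7-methoxy-6-(3-methyl-2-oxobutyl)-3-(3-methylbut-2-en-1-yl)-4H-chromen-4-one F15.
   - Allyl transfer to morpholine with Pd(PPh3)4 (zerovalent palladium, THF, rt) then gives 26.

**Further compounds**
F1 | step 4 | (3,5-dimethoxyphenoxy)triisopropylsilane | COc1cc(OC)cc(O[Si](C(C)C)(C(C)C)C(C)C)c1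
F2 | step 4 | 2,6-dimethoxy-4-(triisopropylsilyloxy)phenyllithium | COc1cc(O[Si](C(C)C)(C(C)C)C(C)C)cc(OC)c1[Li]
F3 | step 4 | 1-[2,6-dimethoxy-4-(triisopropylsilyloxy)phenyl]-3-methylbutan-2-ol (racemic) | COc1cc(O[Si](C(C)C)(C(C)C)C(C)C)cc(OC)c1CC(O)C(C)C
F4 | step 4 | tert-butyl({1-[2,6-dimethoxy-4-(triisopropylsilyloxy)phenyl]-3-methylbutan-2-yl}oxy)dimethylsilane (racemic) | COc1cc(O[Si](C(C)C)(C(C)C)C(C)C)cc(OC)c1CC(O[Si](C)(C)C(C)(C)C)C(C)C
F5 | step 8 | tert-butyl({1-[2,6-dimethoxy-4-(methoxymethoxy)phenyl]-3-methylbutan-2-yl}oxy)dimethylsilane (racemic) | COCOc1cc(OC)c(CC(O[Si](C)(C)C(C)(C)C)C(C)C)c(OC)c1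
F6 | step 8 | {3-[2-(tert-butyldimethylsilyloxy)-3-methylbutyl]-2,4-dimethoxy-6-(methoxymethoxy)phenyl}lithium | COCOc1cc(OC)c(CC(O[Si](C)(C)C(C)(C)C)C(C)C)c(OC)c1[Li]
F7 | step 8 | N-methoxy-N,5-dimethylhex-4-enamide | CC(C)=CCCC(=O)N(C)OC
F8 | step 8 | 1-{3-[2-(tert-butyldimethylsilyloxy)-3-methylbutyl]-2,4-dimethoxy-6-(methoxymethoxy)phenyl}-5-methylhex-4-en-1-one (racemic) | COCOc1cc(OC)c(CC(O[Si](C)(C)C(C)(C)C)C(C)C)c(OC)c1C(=O)CCC=C(C)C
F9 | step 14 | allyl 2,4-bis(allyloxy)benzoate | C=CCOC(=O)c1ccc(OCC=C)cc1OCC=C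
F10 | step 14 | 2,4-bis(allyloxy)benzoic acid | OC(=O)c1ccc(OCC=C)cc1OCC=C
F11 | step 14 | 4-[2-(tert-butyldimethylsilyloxy)-3-methylbutyl]-3,5-dimethoxy-2-(5-methylhex-4-enoyl)phenyl 2,4-bis(allyloxy)benzoate (racemic) | COc1cc(OC(=O)c2ccc(OCC=C)cc2OCC=C)c(C(=O)CCC=C(C)C)c(OC)c1CC(O[Si](C)(C)C(C)(C)C)C(C)C
F12 | step 14 | 1-[2,4-bis(allyloxy)phenyl]-3-{3-[2-(tert-butyldimethylsilyloxy)-3-methylbutyl]-6-hydroxy-2,4-dimethoxyphenyl}-2-(3-methylbut-2-en-1-yl)propane-1,3-dione (mixture of diastereomers) | COc1cc(O)c(C(=O)C(CC=C(C)C)C(=O)c2ccc(OCC=C)cc2OCC=C)c(OC)c1CC(O[Si](C)(C)C(C)(C)C)C(C)C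
F13 | step 14 | 2-[2,4-bis(allyloxy)phenyl]-6-(2-hydroxy-3-methylbutyl)-5,7-dimethoxy-3-(3-methylbut-2-en-1-yl)-4H-chromen-4-one (racemic) | COc1cc2oc(-c3ccc(OCC=C)cc3OCC=C)c(CC=C(C)C)c(=O)c2c(OC)c1CC(O)C(C)C
F14 | step 14 | 2-[2,4-bis(allyloxy)phenyl]-5,7-dimethoxy-6-(3-methyl-2-oxobutyl)-3-(3-methylbut-2-en-1-yl)-4H-chromen-4-one | COc1cc2oc(-c3ccc(OCC=C)cc3OCC=C)c(CC=C(C)C)c(=O)c2c(OC)c1CC(=O)C(C)C
F15 | step 14 | 2-[2,4-bis(allyloxy)phenyl]-5-hydroxy-7-methoxy-6-(3-methyl-2-oxobutyl)-3-(3-methylbut-2-en-1-yl)-4H-chromen-4-one | COc1cc2oc(-c3ccc(OCC=C)cc3OCC=C)c(CC=C(C)C)c(=O)c2c(O)c1CC(=O)C(C)C
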